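In the flask a spent carrier turns fresh at 1.12 min⁻¹ and a fresh carrier turns spent at 1.53 min⁻¹, each reckoned at the charges.

    spent carrier + salt in the second phase ⇌ fresh carrier + spent salt in the second phase (K1 = 0.88, k1 = 0.031 M⁻¹ s⁻¹)
    substrate + fresh carrier → product + spent carrier (k2 = 0.085 M⁻¹ s⁻¹)
    substrate + spent carrier → spent catalyst (k3 = 4.4 × 10⁻⁴ M⁻¹ s⁻¹)

substrate 0.30 M; salt in the second phase 1.20 M; spent carrier 7.5 mM; volume of the second phase over the first 2.0

- in the second phase: salt in the second phase, spent salt in the second phase; everything else is in the first
- charges count per volume of the first phase; a concentration in a rate is the amount of a species over the volume of its own phase; every rate counts per litre of the first phase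
- charge of substrate (flask): 0.30 M

- apparent order in spent carrier when 10% of the substrate are converted (percent change of the rate of making product for one percent more spent carrier charged)
- apparent order in salt in the second phase when 10% of the substrate are converted (percent change of the rate of making product for one percent more salt in the second phase charged)

A rate constant times a concentration says how often one carrier reacts. The salt sits in a second phase of twice the volume of the first, so its own concentration is half its charge, and that half enters the first figure.

Those two figures sum to 2.65 min⁻¹, far above 0.0383 min⁻¹, the rate per substrate with the carrier charge counted as fresh, so I expect the two carrier forms in the flask to balance early and stay balanced as the substrate falls, a quasi-steady state. The loss to spent catalyst takes a spent carrier at 0.007920 min⁻¹, slower than the forward exchange by a factor of 141, so I leave it out of the share.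

At 10% conversion the substrate stands at 90.0% of its charge. The salt, used about once per product, stands at 0.975 of its own. That gives 0.441 for the fresh share, the forward exchange over the sum of the forward exchange and the making of product, with the back step of the exchange left out.

The rate of making product is substrate times carrier times fresh share, so in logarithms the three add and an order is a slope. In this reckoning one percent more carrier moves both forms alike and leaves the share as it is, so I expect order 1 in spent carrier. One percent more salt raises the making rate by one percent, and the logarithm of the share climbs by one minus the share, so I expect 0.559 in salt.

The forecast gives 1.025 and 0.605, on this footing: “Treat the fresh carrier as a quasi-steady intermediate”. Its salt order stands above mine.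

The flask gives 1.0 in spent carrier and 0.61 in salt, with fresh carrier at 42.1% of the catalyst charged after 6.88 min. With twice the salt charged, the salt stands at 0.988 of its charge at 10% conversion, and the fresh share becomes 0.615. I reckon a factor of 1.39 on the rate from that, and the flask with doubled salt shows 1.42.

The numbers of this flask are invented; no experiment stands behind them.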